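The ten-membered carbocycle is disconnected at C1–C2. C2 is an allylic carbinol on the Z-configured C1=C10 alkene, so this bond can come from an alkenylmetal at C1 and an aldehyde at C2. One Nozaki–Hiyama–Kishi reaction closes the ring, creates the C2 stereocentre and carries the alkene geometry over from a (Z)-iodoalkene. The sensitive ylidene butenolide ring (C7, C8, C11, C12, O) travels as a furan and is unmasked afterwards. The precursor is a 2,3,4-trisubstituted furan. It bears the (Z)-3-iodo-2-methylallyl chain on C8, CH2OTBS on C11 and, on C7, the C6–C2 chain with the C6 methacrylate already installed, C4 OTES and the free C2 aldehyde.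

Key step: step 16

Numbering: C1 alkene CH, C2 CHOAc, C3 CH2, C4 C(CH3)OH, C5 CH2, C6 CH–O-methacryloyl, C7 and C8 ring-fusion carbons (lactone O on C8), C9 ylidene CH, C10 C–CH3, C11 butenolide α-carbon, C12 lactone C=O, C13 CH2OH. The target is (2S,4S,6R), with C1=C10 Z and C8=C9 E. O2/O4 and O4/O6 are both 1,3-anti.

Remark on the chemistry: the E descriptor at C8=C9 means that C10 is cis to C7, that is, cis within the ten-membered ring. This geometry is taken as drawn. C8 in 28–30 and C12 in 28 form as mixtures and are written without configuration, because C8 becomes sp2 in step 19.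

Step 1
Reactants: 1 (R)-mevalonolactone
Product: 2 (3R)-3,5-dihydroxy-N-methoxy-N,3-dimethylpentanamide
Conditions: MeNH(OMe)·HCl, AlMe3, CH2Cl2, 0 °C to rt
Reagents that add atoms: N,O-dimethylhydroxylamine hydrochloride CNOC.Cl
Why: Aluminium amide aminolysis of the lactone (Weinreb amide synthesis) opens the ring without touching the C4 stereocentre and keeps the two arms different (amide carbon = C2, CH2OH = C6), whereas full reduction of 1 would give an achiral triol.

Step 2
Reactants: 2 Weinreb amide diol
Product: 3 (3R)-N-methoxy-N,3-dimethyl-3,5-bis(triethylsilyloxy)pentanamide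
Conditions: TESOTf, 2,6-lutidine, CH2Cl2, −78 to 0 °C
Reagents that add atoms: triethylsilyl triflate CC[Si](CC)(CC)OS(=O)(=O)C(F)(F)F
Why: Silylation with a silyl triflate and a hindered pyridine base caps the tertiary C4 hydroxyl together with the primary C6 hydroxyl in one operation and stops relactonisation.

Step 3
Reactants: 3 bis-TES Weinreb amide
Product: 4 (3R)-N-methoxy-N,3-dimethyl-5-oxo-3-(triethylsilyloxy)pentanamide
Conditions: (COCl)2, DMSO, CH2Cl2, −78 to −40 °C; Et3N, −78 °C to rt
Reagents that add atoms: none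
Why: In the direct Swern oxidation of silyl ethers the chlorosulfonium reagent attacks only the unhindered primary OTES group, which leaves as Et3SiCl and becomes the C6 aldehyde, while the tertiary OTES group and the amide stay intact.

Step 4
Reactants: 5 3,4-dibromofuran
Product: 8 (4-bromofuran-3-yl)methanol, via 4-bromo-3-furyllithium 6 (not isolated), via 4-bromofuran-3-carbaldehyde 7 (not isolated)
Conditions: n-BuLi (1.0 equiv), Et2O, −78 °C; DMF; then MeOH, NaBH4, 0 °C
Reagents that add atoms: N,N-dimethylformamide CN(C)C=O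
Why: Bromine–lithium exchange on the symmetrical dibromide can give only one monolithio species, which does not isomerise to a 2-furyllithium at −78 °C, and formylation followed by borohydride reduction in the same flask installs C13.

Step 5
Reactants: 8 (4-bromofuran-3-yl)methanol
Product: 9 [(4-bromofuran-3-yl)methoxy](tert-butyl)dimethylsilane
Conditions: TBSCl, imidazole, CH2Cl2, rt
Reagents that add atoms: tert-butyldimethylsilyl chloride CC(C)(C)[Si](C)(C)Cl
Why: Standard imidazole-promoted silylation of a primary alcohol; TBS is chosen because it survives the later Swern step that consumes a primary TES ether.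

Step 6
Reactants: 9 bromofuran silyl ether; 4 C6 aldehyde
Product: 11 C6-epimeric furyl carbinol Weinreb amide, via 4-(silyloxymethyl)-3-furyllithium 10 (not isolated)
Conditions: 9, n-BuLi, Et2O, −78 °C; 4, −78 °C; AcOH quench at −78 °C
Reagents that add atoms: none
Why: Bromine–lithium exchange and 1,2-addition of the 3-furyllithium form the C6–C7 bond; at −78 °C the aldehyde reacts far faster than the Weinreb amide, and the unselective formation of the C6 carbinol is harmless because C6 is reset in steps 9 and 10.

Step 7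
Reactants: 11 furyl carbinol Weinreb amide
Product: 13 (3S)-1-[4-(TBSO-methyl)furan-3-yl]-3-methyl-3-(triethylsilyloxy)pentane-1,5-diol (C6 epimers), via open-chain hydroxy aldehyde 12 (not isolated)
Conditions: i-Bu2AlH, THF, −78 °C; aq. potassium sodium tartrate; crude, NaBH4, MeOH, 0 °C
Reagents that add atoms: none
Why: Hydride reduction of the Weinreb amide stops at the chelated hemiaminal and releases 12 on work-up, and borohydride then reduces 12 (or its lactol, or any δ-lactone formed from 11) to the same diol, so that no C2 carbonyl group has to face the butyllithium of step 13.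

Step 8
Reactants: 13 C2,C6-diol
Product: 14 (3S)-1-[4-(TBSO-methyl)furan-3-yl]-3-methyl-3,5-bis(triethylsilyloxy)pentan-1-ol (C6 epimers)
Conditions: TESCl (1.05 equiv), imidazole, CH2Cl2, −78 to −40 °C
Reagents that add atoms: triethylsilyl chloride CC[Si](CC)(CC)Cl
Why: Kinetic silylation, in which the unhindered primary C2 hydroxyl reacts much faster than the secondary furyl carbinol flanked by a ring substituent and a neopentyl-type chain.

Step 9
Reactants: 14 C6 carbinol
Product: 15 (3S)-1-[4-(TBSO-methyl)furan-3-yl]-3-methyl-3,5-bis(triethylsilyloxy)pentan-1-one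
Conditions: Dess–Martin periodinane, NaHCO3, CH2Cl2, 0 °C to rt
Reagents that add atoms: none
Why: Buffered Dess–Martin oxidation removes the stereorandom C6 centre under neutral conditions that do not provoke β-elimination of the C4 OTES group.

Step 10
Reactants: 15 furyl ketone
Product: 16 (1R,3S)-1-[4-(TBSO-methyl)furan-3-yl]-3-methyl-3,5-bis(triethylsilyloxy)pentan-1-ol
Conditions: (S)-2-methyl-CBS-oxazaborolidine, BH3·SMe2, THF, −30 °C; MeOH
Reagents that add atoms: none
Why: Corey–Bakshi–Shibata reduction sets C6 by reagent control, the (S)-catalyst giving the (6R) carbinol with the furyl group as the large and the C5 methylene as the small substituent; a hydroxyl-directed reduction from C4 is avoided because a tertiary carbinol whose CH3 and CH2 branches are of similar size gives no reliable chair preference.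

Step 11
Reactants: 17 propargyl alcohol
Product: 19 (Z)-3-iodo-2-methylprop-2-en-1-ol, via cyclic alkenylmagnesium alkoxide 18 (not isolated)
Conditions: MeMgBr (2.5 equiv), CuI (10 mol %), Et2O–THF, −10 °C to rt; I2, 0 °C
Reagents that add atoms: methylmagnesium bromide C[Mg]Br; iodine [I][I]
Why: Copper-catalysed anti carbomagnesiation of propargyl alcohol, in which the magnesium alkoxide holds the new C–Mg bond cis to CH2O in the five-membered chelate 18, and iodinolysis with retention fixes the Z geometry of the later C1=C10 alkene.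

Step 12
Reactants: 19 (Z)-iodoallylic alcohol
Product: 20 (Z)-3-bromo-1-iodo-2-methylprop-1-ene
Conditions: CBr4, PPh3, CH2Cl2, 0 °C
Reagents that add atoms: tetrabromomethane BrC(Br)(Br)Br
Why: Appel reaction; SN2 displacement at the primary allylic carbon under neutral conditions leaves the iodoalkene geometry untouched.

Step 13
Reactants: 16 (6R)-furyl carbinol; 20 (Z)-iodoallyl bromide
Product: 22 (1R,3S)-1-{4-(TBSO-methyl)-2-[(Z)-3-iodo-2-methylallyl]furan-3-yl}-3-methyl-3,5-bis(triethylsilyloxy)pentan-1-ol, via O6,C8-dilithio species 21 (not isolated)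
Conditions: n-BuLi (2.2 equiv), THF, −78 to −20 °C; 20, −78 to −20 °C; H2O
Reagents that add atoms: none
Why: Directed α-lithiation and SN2 allylation, in which the C6 lithium alkoxide guides the second equivalent of n-BuLi to the adjacent ring position C8 (complex-induced proximity effect) rather than to C12 next to the poorly coordinating OTBS group, and iodine–lithium exchange with 20 is uphill because a 2-furyllithium is better stabilised than an alkenyllithium.

Step 14
Reactants: 22 C8-allylated carbinol
Product: 23 C6 methacrylate of 22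
Conditions: methacrylic anhydride, DMAP, Et3N, CH2Cl2, 0 °C to rt
Reagents that add atoms: methacrylic anhydride C=C(C)C(=O)OC(=O)C(C)=C
Why: DMAP-catalysed acylation of the only free hydroxyl installs the final C6 ester now, so that C6 never needs a protecting group and no oxidative ether cleavage is needed later next to the furan and the doubly activated C9 methylene.

Step 15
Reactants: 23 C6 methacrylate
Product: 24 (1R,3R)-1-{4-(TBSO-methyl)-2-[(Z)-3-iodo-2-methylallyl]furan-3-yl}-3-methyl-5-oxo-3-(triethylsilyloxy)pentyl methacrylate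
Conditions: (COCl)2, DMSO, CH2Cl2, −78 to −40 °C; Et3N, −78 to 0 °C
Reagents that add atoms: none
Why: Direct Swern oxidation again picks the only primary TES ether (C2) and leaves the tertiary OTES, the primary OTBS, the ester, the furan and the iodoalkene alone.

Step 16
Reactants: 24 furan-linked (Z)-iodoalkene aldehyde
Product: 26 (2S,4S,6R) furan-fused ten-membered carbocycle bearing the free C2 hydroxyl, via alkenylchromium dichloride 25 (not isolated)
Conditions: CrCl2 (15 equiv), NiCl2 (1 mol % of the CrCl2), DMSO, rt, slow addition of 24 to a final 0.002 M; H2O work-up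
Reagents that add atoms: none
Why: CrCl2 reduces NiCl2 to zerovalent nickel, which inserts into the C1–I bond with retention of the Z geometry; transmetalation to trivalent chromium gives 25, which adds 1,2 to the C2 aldehyde and forms the C1–C2 bond. This is the intramolecular Nozaki–Hiyama–Kishi reaction, a known way to close medium and large carbocycles from iodoalkene aldehydes. The ten-membered ring closes in a 10-exo-trig mode, and the Z C1=C10 alkene and the C7–C8 edge of the furan act as two cis turn elements that hold C1 near C2, so slow addition at high dilution should suffice against oligomerisation. The new C2 stereocentre is set by the substrate: the non-chelating OTES group at C4 should orient the aldehyde with opposed C=O and C4–O dipoles, which favours the 2,4-anti (2S) carbinol, although the ring conformation decides in the end. The step also needs chemoselectivity for the aldehyde, which the low basicity and high oxophilicity of the alkenylchromium reagent secure in the presence of the methacrylate, the furan and the two silyl ethers.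

Step 17
Reactants: 26 macrocyclic allylic alcohol
Product: 27 C2 acetate of 26
Conditions: Ac2O, DMAP, Et3N, CH2Cl2, 0 °C
Reagents that add atoms: acetic anhydride CC(=O)OC(C)=O
Why: DMAP-catalysed acetylation of the only free hydroxyl proceeds with retention at C2.

Step 18
Reactants: 27 furan-fused acetate
Product: 29 C8-hydroxybutenolide, via furan endoperoxide 28 (not isolated)
Conditions: O2, visible light, tetraphenylporphyrin (cat.), i-Pr2NEt, CH2Cl2, −78 °C to rt
Reagents that add atoms: oxygen O=O
Why: [4+2] cycloaddition of singlet oxygen to the electron-rich furan, much faster than an ene reaction at the acetate-deactivated C1=C10 alkene or at the methacrylate, gives 28, and the base-induced Kornblum–DeLaMare-type fragmentation can remove only the C12 hydrogen, which places the carbonyl at C12 and the hydroxyl at C8.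

Step 19
Reactants: 29 C8-hydroxybutenolide
Product: 31 bis-silylated ylidene butenolide (C8=C9 E), via C8 mesylate 30 (not isolated)
Conditions: MsCl, Et3N, CH2Cl2, −40 to 0 °C
Reagents that add atoms: none
Why: Sulfonylation of the hemiketal hydroxyl and E1-type loss of the doubly activated C9 proton (the known dehydration of γ-hydroxybutenolides to γ-ylidenebutenolides) create C8=C9, and the ten-membered ring should favour the ring-cis alkene, which carries the E descriptor because the lactone oxygen outranks C7.

Step 20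
Reactants: 31 bis-silylated ylidene butenolide
Product: 32 CNP0246543.1
Conditions: HF·pyridine, excess pyridine, THF, 0 °C to rt
Reagents that add atoms: none
Why: Fluoride-driven cleavage of both silyl ethers under pyridine-buffered conditions spares the two esters and the ylidene butenolide and avoids base-induced acyl migration.

Compound list
1 | (R)-mevalonolactone | C[C@]1(O)CC(=O)OCC1 | starting material
2 | (3R)-3,5-dihydroxy-N-methoxy-N,3-dimethylpentanamide | CON(C)C(=O)C[C@](C)(O)CCO | intermediate
3 | (3R)-N-methoxy-N,3-dimethyl-3,5-bis(triethylsilyloxy)pentanamide | CON(C)C(=O)C[C@](C)(O[Si](CC)(CC)CC)CCO[Si](CC)(CC)CC | intermediate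
4 | (3R)-N-methoxy-N,3-dimethyl-5-oxo-3-(triethylsilyloxy)pentanamide | CON(C)C(=O)C[C@](C)(O[Si](CC)(CC)CC)CC=O | intermediate
5 | 3,4-dibromofuran | Brc1cocc1Br | starting material
6 | 4-bromo-3-furyllithium | [Li]c1cocc1Br | intermediate
7 | 4-bromofuran-3-carbaldehyde | O=Cc1cocc1Br | intermediate
8 | (4-bromofuran-3-yl)methanol | OCc1cocc1Br | intermediate
9 | [(4-bromofuran-3-yl)methoxy](tert-butyl)dimethylsilane | CC(C)(C)[Si](C)(C)OCc1cocc1Br | intermediate
10 | 4-(tert-butyldimethylsilyloxymethyl)-3-furyllithium | [Li]c1cocc1CO[Si](C)(C)C(C)(C)C | intermediate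
11 | (3R)-5-[4-(TBSO-methyl)furan-3-yl]-5-hydroxy-N-methoxy-N,3-dimethyl-3-(triethylsilyloxy)pentanamide, C6 epimers | CON(C)C(=O)C[C@](C)(O[Si](CC)(CC)CC)CC(O)c1cocc1CO[Si](C)(C)C(C)(C)C | intermediate
12 | (3R)-5-[4-(TBSO-methyl)furan-3-yl]-5-hydroxy-3-methyl-3-(triethylsilyloxy)pentanal, open form of its lactol | O=CC[C@](C)(O[Si](CC)(CC)CC)CC(O)c1cocc1CO[Si](C)(C)C(C)(C)C | intermediate
13 | (3S)-1-[4-(TBSO-methyl)furan-3-yl]-3-methyl-3-(triethylsilyloxy)pentane-1,5-diol, C6 epimers | OCC[C@](C)(O[Si](CC)(CC)CC)CC(O)c1cocc1CO[Si](C)(C)C(C)(C)C | intermediate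
14 | (3S)-1-[4-(TBSO-methyl)furan-3-yl]-3-methyl-3,5-bis(triethylsilyloxy)pentan-1-ol, C6 epimers | CC[Si](CC)(CC)OCC[C@](C)(O[Si](CC)(CC)CC)CC(O)c1cocc1CO[Si](C)(C)C(C)(C)C | intermediate
15 | (3S)-1-[4-(TBSO-methyl)furan-3-yl]-3-methyl-3,5-bis(triethylsilyloxy)pentan-1-one | CC[Si](CC)(CC)OCC[C@](C)(O[Si](CC)(CC)CC)CC(=O)c1cocc1CO[Si](C)(C)C(C)(C)C | intermediate
16 | (1R,3S)-1-[4-(TBSO-methyl)furan-3-yl]-3-methyl-3,5-bis(triethylsilyloxy)pentan-1-ol | CC[Si](CC)(CC)OCC[C@](C)(O[Si](CC)(CC)CC)C[C@@H](O)c1cocc1CO[Si](C)(C)C(C)(C)C | intermediate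
17 | propargyl alcohol | C#CCO | starting material
18 | cyclic alkenylmagnesium alkoxide (4-methyl-1-oxa-2-magnesacyclopent-3-ene) | CC1=C[Mg]OC1 | intermediate
19 | (Z)-3-iodo-2-methylprop-2-en-1-ol | OC/C(C)=C\I | intermediate
20 | (Z)-3-bromo-1-iodo-2-methylprop-1-ene | BrC/C(C)=C\I | intermediate
21 | O6,C8-dilithio derivative of 16 | CC[Si](CC)(CC)OCC[C@](C)(O[Si](CC)(CC)CC)C[C@@H](O[Li])c1c([Li])occ1CO[Si](C)(C)C(C)(C)C | intermediate
22 | (1R,3S)-1-{4-(TBSO-methyl)-2-[(Z)-3-iodo-2-methylallyl]furan-3-yl}-3-methyl-3,5-bis(triethylsilyloxy)pentan-1-ol | CC[Si](CC)(CC)OCC[C@](C)(O[Si](CC)(CC)CC)C[C@@H](O)c1c(C/C(C)=C\I)occ1CO[Si](C)(C)C(C)(C)C | intermediate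
23 | C6 methacrylate of 22, (4S,6R) | CC[Si](CC)(CC)OCC[C@](C)(O[Si](CC)(CC)CC)C[C@@H](OC(=O)C(C)=C)c1c(C/C(C)=C\I)occ1CO[Si](C)(C)C(C)(C)C | intermediate
24 | furan-linked (Z)-iodoalkene aldehyde, (4R,6R): C2 aldehyde, C4 OTES, C6 methacrylate, C13 OTBS | O=CC[C@](C)(O[Si](CC)(CC)CC)C[C@@H](OC(=O)C(C)=C)c1c(C/C(C)=C\I)occ1CO[Si](C)(C)C(C)(C)C | intermediate
25 | alkenylchromium dichloride derived from 24 | O=CC[C@](C)(O[Si](CC)(CC)CC)C[C@@H](OC(=O)C(C)=C)c1c(C/C(C)=C\[Cr](Cl)Cl)occ1CO[Si](C)(C)C(C)(C)C | intermediate
26 | (2S,4S,6R) furan-fused ten-membered carbocycle: C2 OH, C4 OTES, C6 methacrylate, C13 OTBS, C1=C10 Z | C=C(C)C(=O)O[C@@H]1C[C@@](C)(O[Si](CC)(CC)CC)C[C@H](O)/C=C(C)\Cc2occ(CO[Si](C)(C)C(C)(C)C)c21 | intermediate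
27 | C2 acetate of 26 | C=C(C)C(=O)O[C@@H]1C[C@@](C)(O[Si](CC)(CC)CC)C[C@H](OC(C)=O)/C=C(C)\Cc2occ(CO[Si](C)(C)C(C)(C)C)c21 | intermediate
28 | C8,C12-endoperoxide of 27 | C=C(C)C(=O)O[C@@H]1C[C@@](C)(O[Si](CC)(CC)CC)C[C@H](OC(C)=O)/C=C(C)\CC23OOC(O2)C(CO[Si](C)(C)C(C)(C)C)=C13 | intermediate
29 | C8-hydroxybutenolide (C12 lactone carbonyl, C8 hemiketal epimers) | C=C(C)C(=O)O[C@@H]1C[C@@](C)(O[Si](CC)(CC)CC)C[C@H](OC(C)=O)/C=C(C)\CC2(O)OC(=O)C(CO[Si](C)(C)C(C)(C)C)=C12 | intermediate
30 | C8 mesylate of 29 | C=C(C)C(=O)O[C@@H]1C[C@@](C)(O[Si](CC)(CC)CC)C[C@H](OC(C)=O)/C=C(C)\CC2(OS(C)(=O)=O)OC(=O)C(CO[Si](C)(C)C(C)(C)C)=C12 | intermediate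
31 | O4-TES, O13-TBS ether of the target (C1=C10 Z, C8=C9 E) | C=C(C)C(=O)O[C@@H]1C[C@@](C)(O[Si](CC)(CC)CC)C[C@H](OC(C)=O)/C=C(C)\C=C2\OC(=O)C(CO[Si](C)(C)C(C)(C)C)=C21 | intermediate
32 | CNP0246543.1 | C=C(C)C(=O)O[C@@H]1C[C@@](C)(O)C[C@H](OC(C)=O)/C=C(C)\C=C2\OC(=O)C(CO)=C21 | target

Total step count: 20. Longest linear sequence: 16 steps (steps 1–3, 6–10 and 13–20, from 1).

Steps most likely to fail

Step 16. What may go wrong is poor facial selectivity at the C2 aldehyde during ring closure, so that the 2,4-syn carbinol forms in quantity. The fallback sets out from 24 and returns at 26. The cyclisation is then used only to build the ring. The (2R)-alcohol F1, alone or mixed with 26, is oxidised with Dess–Martin periodinane to the macrocyclic enone F2. F2 is reduced under reagent control with (R)-2-methyl-CBS-oxazaborolidine and catecholborane in toluene at −78 °C. The alkenyl group serves as the large substituent and the C3 methylene as the small one, which should give 26.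

Step 19. What may go wrong is loss of the C9 proton from a conformer that leads to the ring-trans alkene. The fallback sets out from 29 and returns at 31. The geometry is corrected after the elimination instead of being demanded from it. The (8Z)-isomer F3 is separated and equilibrated with catalytic I2 under visible light, or by sensitised photoisomerisation with recycling of recovered F3, to give 31.

Step 13. What may go wrong is competing metalation at C12 next to the CH2OTBS group. The fallback sets out from 16 and 20 and returns at 29. Selective metalation is replaced by exhaustive metalation.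
- With n-BuLi (3.5 equiv) and HMPA in THF at or below −20 °C, both ring α-positions are lithiated.
- The C12 anion is consumed by the known 1,4 O-to-C silyl shift (retro-Brook rearrangement) of the neighbouring OTBS group, so C8 carries the only remaining carbanion.
- Bromide 20 then gives the C12-silylated diol F4, and TBSCl with imidazole re-silylates the primary O13 to give the alcohol F5.
- The conditions of steps 14 to 17 lead through the methacrylate F6, the aldehyde F7, the macrocyclic alcohol F8 and the acetate F9.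
- Sensitised photooxygenation of the 2-silylfuran F9 needs no base. The silyl group moves from C12 to the peroxide oxygen, and hydrolysis of the silyl ester on work-up gives 29.

Further compounds
F1 | step 16 | (2R)-epimer of 26 | C=C(C)C(=O)O[C@@H]1C[C@@](C)(O[Si](CC)(CC)CC)C[C@@H](O)/C=C(C)\Cc2occ(CO[Si](C)(C)C(C)(C)C)c21
F2 | step 16 | macrocyclic C2 enone | C=C(C)C(=O)O[C@@H]1C[C@@](C)(O[Si](CC)(CC)CC)CC(=O)/C=C(C)\Cc2occ(CO[Si](C)(C)C(C)(C)C)c21
F3 | step 19 | (8Z)-isomer of 31 | C=C(C)C(=O)O[C@@H]1C[C@@](C)(O[Si](CC)(CC)CC)C[C@H](OC(C)=O)/C=C(C)\C=C2/OC(=O)C(CO[Si](C)(C)C(C)(C)C)=C21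
F4 | step 13 | C12-TBS, C13-OH analogue of 22 | CC[Si](CC)(CC)OCC[C@](C)(O[Si](CC)(CC)CC)C[C@@H](O)c1c(C/C(C)=C\I)oc([Si](C)(C)C(C)(C)C)c1CO
F5 | step 13 | C12-TBS analogue of 22 | CC[Si](CC)(CC)OCC[C@](C)(O[Si](CC)(CC)CC)C[C@@H](O)c1c(C/C(C)=C\I)oc([Si](C)(C)C(C)(C)C)c1CO[Si](C)(C)C(C)(C)C
F6 | step 13 | C12-TBS analogue of 23 | CC[Si](CC)(CC)OCC[C@](C)(O[Si](CC)(CC)CC)C[C@@H](OC(=O)C(C)=C)c1c(C/C(C)=C\I)oc([Si](C)(C)C(C)(C)C)c1CO[Si](C)(C)C(C)(C)C
F7 | step 13 | C12-TBS analogue of 24 | O=CC[C@](C)(O[Si](CC)(CC)CC)C[C@@H](OC(=O)C(C)=C)c1c(C/C(C)=C\I)oc([Si](C)(C)C(C)(C)C)c1CO[Si](C)(C)C(C)(C)C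
F8 | step 13 | C12-TBS analogue of 26 | C=C(C)C(=O)O[C@@H]1C[C@@](C)(O[Si](CC)(CC)CC)C[C@H](O)/C=C(C)\Cc2oc([Si](C)(C)C(C)(C)C)c(CO[Si](C)(C)C(C)(C)C)c21
F9 | step 13 | C12-TBS analogue of 27 | C=C(C)C(=O)O[C@@H]1C[C@@](C)(O[Si](CC)(CC)CC)C[C@H](OC(C)=O)/C=C(C)\Cc2oc([Si](C)(C)C(C)(C)C)c(CO[Si](C)(C)C(C)(C)C)c21
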